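**Slow clock.** Slowness rules here: Saturday's flask needed 30.0 h to bring G down to 48.2%.

| flask | G | Q | remark | time |
|---|---|---|---|---|
| Friday's | 0.026 M | 0.95 equiv | run made earlier |  |
| Saturday's | 0.037 M | 0.95 equiv | run made earlier |  |
| teal | 0.052 M | 0.950 equiv |  | 2.5 d |
| violet | 0.040 M | 0.950 equiv |  | 0.60 d |

| run | time / h | D / % | G / % |
|---|---|---|---|
| Friday's | 3.00 | 4.7 | 94.3 |
| Friday's | 6.00 | 11.1 | 89.5 |
| Friday's | 12.0 | 18.0 | 80.5 |
| Friday's | 20.0 | 23.8 | 72.4 |
| Friday's | 40.0 | 36.8 | 54.2 |
| Saturday's | 8.00 | 15.8 | 83.1 |
| Saturday's | 15.0 | 25.6 | 70.2 |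
| Saturday's | 25.0 | 34.6 | 55.8 |
| Saturday's | 30.0 | 40.6 | 48.2 |
| Saturday's | 40.0 | 44.8 | 39.9 |

(readings scatter by 1 percentage point)
1. the flask that ends with the higher amount of D, in percent of the G charged, or "neither" when 2 percentage points or less lies between them (teal / violet / neither)
2. final D, as a percentage of the G charged, in teal
3. final D, as a percentage of the G charged, in violet
- where the amount of G changes, what is given in equivalents or mol% on it follows

**Common clock.** Friday's 40.0 h and Saturday's 25.0 h leave similar G, 54.2% and 55.8%, at exposures (starting c_G times time) of 1.04 M·h and 0.925 M·h. So exposure serves as the clock, and the half-exposure, read from Saturday's flask, is 1.11 M·h.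

**The ladder.** On the first rung, up to 15.0 h in Saturday's flask, D gains 6.10 times the G that goes unseen. From there to 40.0 h this split, a selectivity factor, reads 1.73. The top rung is my reckoning: past that reading the split is even. The end mark of D, the last D read plus half the last G read, is then 64.8%.

**Reckoning.** Violet reaches 0.576 M·h, beside Saturday's 15.0 h reading, so its D is near 25.6%. Teal reaches 3.12 M·h; a second-order fall leaves G near 26.2%, so its D is near 51.6%.

**Result.** The forecast, placing teal “near the D plateau”, gives teal, with 51% and 27%. The flasks give 59.0% in teal and 27.0% in violet.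

    G + Q → D + Z (k = 0.0116 M⁻¹ min⁻¹)
    G + Z → X (k = 0.0116 M⁻¹ min⁻¹)

**Not at rest.** At 2.50 d teal still holds 17% of its G. At 25.0 d teal has D 67.1%, X 32.9% and G 0%, so D gains about half of that G, and the end mark lies 2.3 percentage points below. Teal makes Z 2.69 times as fast as it uses it at 0.527 d, but 1.03 times at 2.50 d. At 2.50 d teal's G stands lower than my 26.2%, and its D higher than my 51.6%.

**Second flask.** A neighbour of teal, charged with 0.13 M of G and run for the same time, reaches 7.03 half-exposures, so the same second-order fall leaves its G near 12.5% and the end mark puts its D near 58.5%. The computed D of that neighbour is higher than this figure, at 66.2%, with G at 2.0%.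

The numbers in the tables are simulated with made-up constants, and the scatter is random.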